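The pitfall was to watch X. At 4.00 h X stood at 45.8% in Friday's run and 55.6% in Monday's, while J stood at 6.7% and 35.1%. Monday's run carried more L, 4 equiv against 0.48 equiv. The five new flasks differ in L.

in all of them: X 0.30 M
- Friday's: L 0.48 equiv; G 2 equiv; Q 0.030 M; run made earlier
- Monday's: L 4 equiv; G 2 equiv; Q 0.030 M; run made earlier
- amber: L 3.00 equiv; G 2.00 equiv; Q 0.0300 M; time 4.0 h
- red: L 1.50 equiv; G 2.00 equiv; Q 0.0300 M; time 4.0 h
- violet: L 0.380 equiv; G 2.00 equiv; Q 0.0300 M; time 4.0 h
- green: L 1.00 equiv; G 2.00 equiv; Q 0.0300 M; time 4.0 h
- ochre: L 0.750 equiv; G 2.00 equiv; Q 0.0300 M; time 4.0 h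

- Friday's (time / h: J / %, X / %): 0.333: 1.1, 92.5; 0.500: 0.7, 88.5; 0.667: 0, 82.6; 1.00: 1.1, 79.1; 1.50: 2.0, 69.2; 2.50: 3.8, 58.8; 4.00: 6.7, 45.8
- Monday's (time / h: J / %, X / %): 0.333: 0, 93.6; 0.500: 0, 87.5; 0.667: 1.6, 86.4; 1.00: 3.4, 79.1; 1.50: 9.6, 74.0; 2.50: 20.4, 63.5; 4.00: 35.1, 55.6

(standard deviation of a reading: 1 percentage point)



- the flasks by amount of J, in percent of the X charged, highest first, at 4.0 h (amber / red / violet / green / ochre)
- the same order at 30 h (amber / red / violet / green / ochre)
- the amount of J, in percent of the X charged of the flask you put first, at 4.0 h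
- the amount of J, in percent of the X charged of the flask you put last, at 4.0 h

I followed one molecule of X. I took it that once it had left X, it was either J or still on its way. I therefore read the last row of each table. Friday's gave 0.141, and that ratio of J to what has left X but isn't J is what I carried: the arrival odds. Monday's row gave 3.77, far higher, though this is a reading on a small difference, with 1 percentage point on each term.

Between the two rows, the odds rose as L to the power 1.55. So I gave amber odds of 2.42. Violet, which lies below Friday's L, got 0.0982 by extrapolation. Odds become a share through odds/(1 + odds). I took the X lost from the nearer run, which gave J of 31.4% in amber and 4.85% in violet. I ranked the flasks by L. The odds gave me no order for 30 h.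

The forecast gave amber > red > green > ochre > violet at 4.0 h and amber > red > green > ochre > violet at 30 h, with J at 4.0 h of 29% in its first flask and 5.5% in its last. Of amber and red late on, it said “their order is uncertain”. My top was higher and my low was lower.

    X + G → E (k = 0.420 /M/h)
    G + L → D (k = 0.160 /M/h)
    E + D → J (k = 5.90 /M/h)
    L + Q → Z (k = 41.0 /M/h)

The flasks gave amber > red > green > ochre > violet at 4.0 h, with J of 32.7% in the first and 5.58% in the last. At 30 h they gave red > amber > green > ochre > violet, red 80.4% and amber 75.6%. What had left X and wasn't J was E, the intermediate. Amber's odds at 4.0 h were 2.07 against my 2.42. Violet's were 0.111 against my 0.0982, below Friday's 0.141. At 4.0 h neither amber nor violet had come to rest. Ten times the time took amber's odds to 1660, with J 76.3%, X 23.7% and G 0.544% of its charge. Violet's odds reached 0.312, with J 23.6% and E still 75.6%.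

The readings come from a simulation on assumed constants, noise included.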